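## Retrosynthetic overview

1. The target comes from a reagent-controlled 1,2-reduction of the macrocyclic C4 enone (sets C4), after benzoylation of the C9 hydroxyl.
2. The ten-membered ring (the only ring) is closed at C8–C9 by intramolecular allylboration of an α-chiral allylboronate, made in the same flask by copper-catalysed 1,4-borylation of an open-chain trienone aldehyde (sets C9 and the Z C6=C7 bond).
3. The trienone aldehyde comes from a carbonylative Stille union (C3–C4–C5) of a (Z)-alkenyl iodide that carries the β-acetoxy aldehyde with a dienylstannane and CO.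
4. The (Z)-alkenyl iodide comes from alkoxide-directed trans-hydroalumination/iodination of an alkynediol (Z C2=C3), then selective oxidation and acetylation.
5. C10 and C1 come from a diarylprolinol-catalysed anti cross-aldol of 3-methylbutanal with but-2-ynal.

Assumption: ring atoms are labelled C1 (CH–OAc), C2=C3(CH3), C4 (CH–OH), C5 (CH2), C6=C7(CH3), C8 (CH2), C9 (CH–OBz), C10 (CH–iPr); the same labels are used for open-chain precursors. In this numbering the target is 1S,2Z,4R,6Z,9S,10R.
Assumption: but-2-ynal is bought, or freed from its commercial diethyl acetal with aqueous formic acid just before use.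

## Route

Step 1
Reactants: 1 3-methylbutanal; 2 but-2-ynal
Product: 4 (2R,3R)-2-(propan-2-yl)hex-4-yne-1,3-diol, via aldol aldehyde 3 (not isolated)
Conditions: (S)-α,α-bis[3,5-bis(trifluoromethyl)phenyl]pyrrolidin-2-ylmethanol (10 mol%), H2O (3 equiv), 1,4-dioxane, 23 °C; then NaBH4, MeOH, 0 °C
Reagents that add atoms: none
Why: Enamine cross-aldol of the Hayashi type: the E-enamine of 1 adds to the ynal, which is held by a hydrogen bond to the catalyst hydroxyl in the same arrangement that makes proline aldols anti, so C10 and C1 are set together (anti, 2S,3R in 3) and NaBH4 then traps the labile aldol as the diol.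

Step 2
Reactants: 4 (2R,3R)-2-(propan-2-yl)hex-4-yne-1,3-diol
Product: 5 (2R,3R,4Z)-5-iodo-2-(propan-2-yl)hex-4-ene-1,3-diol
Conditions: NaAlH2(OCH2CH2OCH3)2 (3 equiv), THF, 0 to 23 °C; EtOAc; then I2, THF, −78 to 0 °C; aq. Na2S2O3, aq. KNaC4H4O6
Reagents that add atoms: iodine, [I][I]
Why: Alkoxide-directed trans-hydroalumination of a propargylic alcohol places aluminium on the distal alkyne carbon inside a five-membered alkoxyalanate, and iodinolysis with retention gives the (Z)-alkenyl iodide, which fixes the C2=C3 geometry without touching C10 or C1.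

Step 3
Reactants: 5 (2R,3R,4Z)-5-iodo-2-(propan-2-yl)hex-4-ene-1,3-diol
Product: 7 (2Z,4R,5S)-5-formyl-2-iodo-6-methylhept-2-en-4-yl acetate, via hydroxy aldehyde 6 (not isolated)
Conditions: TEMPO (10 mol%), PhI(OAc)2 (1.1 equiv), CH2Cl2, 0 to 23 °C; then Ac2O, pyridine, DMAP (2 mol%), −20 °C; cold work-up, used at once
Reagents that add atoms: acetic anhydride, CC(=O)OC(C)=O
Why: The TEMPO/PhI(OAc)2 oxoammonium oxidation takes the primary alcohol much faster than the hindered secondary allylic one, and acetylating the α-branched aldol cold in the same flask installs the final C1 ester before elimination or epimerisation can set in.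

Step 4
Reactants: 8 2-methylbut-1-en-3-yne
Product: 9 tributyl[(1E)-3-methylbuta-1,3-dien-1-yl]stannane
Conditions: Bu3SnH (1.0 equiv), AIBN (5 mol%), PhMe, 80 °C; distillation
Reagents that add atoms: tributyltin hydride, CCCC[SnH](CCCC)CCCC
Why: Radical hydrostannation of the terminal alkyne is anti-Markovnikov and equilibrates under the stannyl-radical conditions to the (E)-dienylstannane.

Step 5
Reactants: 7 (2Z,4R,5S)-5-formyl-2-iodo-6-methylhept-2-en-4-yl acetate; 9 tributyl[(1E)-3-methylbuta-1,3-dien-1-yl]stannane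
Product: 10 (2S,3S,4Z,7E)-5,9-dimethyl-1,6-dioxo-2-(propan-2-yl)deca-4,7,9-trien-3-yl acetate
Conditions: Pd2(dba)3 (2.5 mol%), AsPh3 (20 mol%), CO (1 atm), NMP, 45 °C; aq. KF
Reagents that add atoms: carbon monoxide, [C-]#[O+]
Why: Carbonylative Stille coupling, with oxidative addition into the C–I bond and CO insertion both proceeding with retention and no base present, joins C3–C4–C5 and keeps the Z geometry and the β-acetoxy aldehyde intact.

Step 6
Reactants: 10 (2S,3S,4Z,7E)-5,9-dimethyl-1,6-dioxo-2-(propan-2-yl)deca-4,7,9-trien-3-yl acetate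
Product: 12 (1S,2Z,6Z,9S,10R)-9-hydroxy-3,7-dimethyl-4-oxo-10-(propan-2-yl)cyclodeca-2,6-dien-1-yl acetate, via allylboronate 11 (not isolated)
Conditions: CuCl (5 mol%), Tol-BINAP (6 mol%, the enantiomer that gives 6S), NaOtBu (6 mol%), B2pin2 (1.1 equiv), MeOH (2 equiv), THF, −20 °C; then PhMe to 2 mM, (PhO)2P(O)OH (10 mol%), 40 °C; aq. NaHCO3
Reagents that add atoms: none
Why: Proposed new method: a tandem copper-catalysed enantioselective 1,4-borylation and intramolecular allylboration that closes a medium ring, in which Cu–B(pin) adds to C6 of the less hindered, disubstituted enone arm (the ligand hand is fixed on a model enone so that C6 is S) and methanol protonates the enolate to give the α-chiral 2-methylallyl boronate 11, whose allyl unit then attacks the tethered C9 aldehyde through a six-membered chair transition state with the C5 substituent axial (favoured by 1,2-allylic strain with the C7 methyl and by the ring being formed), so that C8–C9 forms with full allylic transposition, the new C6=C7 bond is Z, and the boron-bearing centre is relayed to C9 (6S gives 9S, which is also the Felkin and 1,3-anti face); the closest known reaction types are copper-catalysed β-borylation of enones and dienones, copper-catalysed borylative aldol cyclisations, and chirality-transfer allylboration of aldehydes by α-substituted allyl pinacol boronates, none of which has been used to close a ten-membered carbocycle.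

Step 7
Reactants: 12 (1S,2Z,6Z,9S,10R)-9-hydroxy-3,7-dimethyl-4-oxo-10-(propan-2-yl)cyclodeca-2,6-dien-1-yl acetate
Product: 13 (1S,2Z,6Z,9S,10R)-9-(benzoyloxy)-3,7-dimethyl-4-oxo-10-(propan-2-yl)cyclodeca-2,6-dien-1-yl acetate
Conditions: BzCl (1.5 equiv), pyridine, DMAP (10 mol%), CH2Cl2, 0 to 23 °C
Reagents that add atoms: benzoyl chloride, O=C(Cl)c1ccccc1
Why: DMAP-catalysed acylation of the only free hydroxyl group, at a temperature where the skipped (β,γ) enone does not move into conjugation.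

Step 8
Reactants: 13 (1S,2Z,6Z,9S,10R)-9-(benzoyloxy)-3,7-dimethyl-4-oxo-10-(propan-2-yl)cyclodeca-2,6-dien-1-yl acetate
Product: 14 (1S,2Z,4R,6Z,9S,10R)-9-(benzoyloxy)-4-hydroxy-3,7-dimethyl-10-(propan-2-yl)cyclodeca-2,6-dien-1-yl acetate
Conditions: (S)-2-methyl-CBS-oxazaborolidine (0.5 equiv), catecholborane (2 equiv), PhMe, −78 °C; MeOH, pH 7 buffer
Reagents that add atoms: none
Why: Corey–Bakshi–Shibata reduction, in which the (S)-oxazaborolidine binds the enone with the alkenyl arm as the large group and delivers hydride in a 1,2 sense to give the 4R allylic alcohol, while catecholborane at −78 °C leaves the esters and the alkenes alone.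

## Compound list

1 | 3-methylbutanal | CC(C)CC=O | starting material
2 | but-2-ynal | CC#CC=O | starting material
3 | (2S,3R)-3-hydroxy-2-(propan-2-yl)hex-4-ynal | O=C[C@@H](C(C)C)[C@@H](O)C#CC | intermediate
4 | (2R,3R)-2-(propan-2-yl)hex-4-yne-1,3-diol | OC[C@@H](C(C)C)[C@@H](O)C#CC | intermediate
5 | (2R,3R,4Z)-5-iodo-2-(propan-2-yl)hex-4-ene-1,3-diol | OC[C@@H](C(C)C)[C@@H](O)/C=C(/C)I | intermediate
6 | (2S,3R,4Z)-3-hydroxy-5-iodo-2-(propan-2-yl)hex-4-enal | O=C[C@@H](C(C)C)[C@@H](O)/C=C(/C)I | intermediate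
7 | (2Z,4R,5S)-5-formyl-2-iodo-6-methylhept-2-en-4-yl acetate | O=C[C@@H](C(C)C)[C@@H](OC(C)=O)/C=C(/C)I | intermediate
8 | 2-methylbut-1-en-3-yne | C=C(C)C#C | starting material
9 | tributyl[(1E)-3-methylbuta-1,3-dien-1-yl]stannane | CCCC[Sn](CCCC)(CCCC)/C=C/C(C)=C | intermediate
10 | (2S,3S,4Z,7E)-5,9-dimethyl-1,6-dioxo-2-(propan-2-yl)deca-4,7,9-trien-3-yl acetate | O=C[C@@H](C(C)C)[C@@H](OC(C)=O)/C=C(/C)C(=O)/C=C/C(C)=C | intermediate
11 | (2S,3S,4Z,8S)-5,9-dimethyl-1,6-dioxo-2-(propan-2-yl)-8-(4,4,5,5-tetramethyl-1,3,2-dioxaborolan-2-yl)deca-4,9-dien-3-yl acetate | O=C[C@@H](C(C)C)[C@@H](OC(C)=O)/C=C(/C)C(=O)C[C@H](B1OC(C)(C)C(C)(C)O1)C(C)=C | intermediate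
12 | (1S,2Z,6Z,9S,10R)-9-hydroxy-3,7-dimethyl-4-oxo-10-(propan-2-yl)cyclodeca-2,6-dien-1-yl acetate | CC(=O)O[C@H]1/C=C(/C)C(=O)C/C=C(/C)C[C@H](O)[C@H]1C(C)C | intermediate
13 | (1S,2Z,6Z,9S,10R)-9-(benzoyloxy)-3,7-dimethyl-4-oxo-10-(propan-2-yl)cyclodeca-2,6-dien-1-yl acetate | CC(=O)O[C@H]1/C=C(/C)C(=O)C/C=C(/C)C[C@H](OC(=O)c2ccccc2)[C@H]1C(C)C | intermediate
14 | (1S,2Z,4R,6Z,9S,10R)-9-(benzoyloxy)-4-hydroxy-3,7-dimethyl-10-(propan-2-yl)cyclodeca-2,6-dien-1-yl acetate (CNP0125882.1) | CC(=O)O[C@H]1/C=C(/C)[C@H](O)C/C=C(/C)C[C@H](OC(=O)c2ccccc2)[C@H]1C(C)C | target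

## Step count and risks

Total step count: 8. Longest linear sequence: 7 (steps 1, 2, 3, 5, 6, 7, 8); step 4 makes the side reagent 9.

The three steps most likely to fail are steps 6, 3 and 8.

Step 6 is the proposed new tandem borylation/allylboration. Its risks are 1,6- instead of 1,4-borylation, attack of Cu–B(pin) on the aldehyde or the allylic acetate, aldol closure of the copper enolate, base-induced loss of the C10 configuration, and intermolecular allylation. The fallback uses known chemistry only, sets out from 7 and comes back to the route at 14. BF3·OEt2-mediated Hosomi–Sakurai addition of trimethyl(2-methylallyl)silane to 7, where Felkin and 1,3-anti control point the same way, gives (2Z,4R,5R,6S)-6-hydroxy-2-iodo-8-methyl-5-(propan-2-yl)nona-2,8-dien-4-yl acetate F1. Benzoylation (BzCl, pyridine, DMAP) gives (2Z,4R,5R,6S)-4-(acetyloxy)-2-iodo-8-methyl-5-(propan-2-yl)nona-2,8-dien-6-yl benzoate F2. Reductive carbonylation (Pd(PPh3)4, CO, Bu3SnH, THF, 50 °C) gives the Z-enal (2Z,4S,5R,6S)-4-(acetyloxy)-2,8-dimethyl-1-oxo-5-(propan-2-yl)nona-2,8-dien-6-yl benzoate F3. Chiral phosphoric acid-catalysed allylboration with allylB(pin) and (R)-3,3′-bis(2,4,6-triisopropylphenyl)-1,1′-binaphthyl-2,2′-diyl hydrogen phosphate sets C4 and gives (4R,5Z,7S,8R,9S)-7-(acetyloxy)-4-hydroxy-5,11-dimethyl-8-(propan-2-yl)dodeca-1,5,11-trien-9-yl benzoate F4; the catalyst hand is chosen by analogy with aryl and alkenyl aldehydes and should be confirmed. Ring-closing metathesis between the allyl and 2-methylallyl ends (second-generation Grubbs catalyst RuCl2(PCy3)(H2IMes)(=CHPh), 1 mM PhMe, 60 °C) then closes the ten-membered ring with the Z trisubstituted C6=C7 bond and gives 14 directly.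

Step 3 may fail through partial oxidation of the secondary allylic alcohol, or through elimination or C10 epimerisation of the aldol during acetylation. The fallback separates the two hydroxyls with a protecting group instead of relying on chemoselective oxidation; it sets out from 5 and comes back at 7. TBSCl/imidazole silylates the primary alcohol to give (2R,3R,4Z)-1-{[tert-butyl(dimethyl)silyl]oxy}-5-iodo-2-(propan-2-yl)hex-4-en-3-ol F5. Ac2O/pyridine/DMAP gives (2Z,4R,5R)-5-({[tert-butyl(dimethyl)silyl]oxy}methyl)-2-iodo-6-methylhept-2-en-4-yl acetate F6. HF·pyridine frees the primary alcohol to give (2Z,4R,5R)-5-(hydroxymethyl)-2-iodo-6-methylhept-2-en-4-yl acetate F7, and buffered Dess–Martin periodinane (NaHCO3, CH2Cl2) then gives 7 without ever exposing a free aldol to base.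

Step 8 may fail if the macrocycle overrides the catalyst, or if the skipped enone isomerises. The fallback replaces reagent control by substrate control plus inversion; it sets out from 13 and comes back at 14. Luche reduction (NaBH4, CeCl3·7H2O, MeOH, −78 °C) is run under ring control; if it delivers the C4 epimer (1S,2Z,4S,6Z,9S,10R)-9-(benzoyloxy)-4-hydroxy-3,7-dimethyl-10-(propan-2-yl)cyclodeca-2,6-dien-1-yl acetate F8, Mitsunobu inversion with chloroacetic acid (PPh3, DIAD) gives (1S,2Z,4R,6Z,9S,10R)-9-(benzoyloxy)-4-[(chloroacetyl)oxy]-3,7-dimethyl-10-(propan-2-yl)cyclodeca-2,6-dien-1-yl acetate F9. Thiourea/NaHCO3 in EtOH then removes only the chloroacetyl group to give 14.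

Further compounds
F1 | step 6 | (2Z,4R,5R,6S)-6-hydroxy-2-iodo-8-methyl-5-(propan-2-yl)nona-2,8-dien-4-yl acetate | CC(=C)C[C@H](O)[C@@H](C(C)C)[C@@H](OC(C)=O)/C=C(/C)I
F2 | step 6 | (2Z,4R,5R,6S)-4-(acetyloxy)-2-iodo-8-methyl-5-(propan-2-yl)nona-2,8-dien-6-yl benzoate | CC(=C)C[C@H](OC(=O)c1ccccc1)[C@@H](C(C)C)[C@@H](OC(C)=O)/C=C(/C)I
F3 | step 6 | (2Z,4S,5R,6S)-4-(acetyloxy)-2,8-dimethyl-1-oxo-5-(propan-2-yl)nona-2,8-dien-6-yl benzoate | CC(=C)C[C@H](OC(=O)c1ccccc1)[C@@H](C(C)C)[C@@H](OC(C)=O)/C=C(/C)C=O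
F4 | step 6 | (4R,5Z,7S,8R,9S)-7-(acetyloxy)-4-hydroxy-5,11-dimethyl-8-(propan-2-yl)dodeca-1,5,11-trien-9-yl benzoate | CC(=C)C[C@H](OC(=O)c1ccccc1)[C@@H](C(C)C)[C@@H](OC(C)=O)/C=C(/C)[C@H](O)CC=C
F5 | step 3 | (2R,3R,4Z)-1-{[tert-butyl(dimethyl)silyl]oxy}-5-iodo-2-(propan-2-yl)hex-4-en-3-ol | CC(C)(C)[Si](C)(C)OC[C@@H](C(C)C)[C@@H](O)/C=C(/C)I
F6 | step 3 | (2Z,4R,5R)-5-({[tert-butyl(dimethyl)silyl]oxy}methyl)-2-iodo-6-methylhept-2-en-4-yl acetate | CC(C)(C)[Si](C)(C)OC[C@@H](C(C)C)[C@@H](OC(C)=O)/C=C(/C)I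
F7 | step 3 | (2Z,4R,5R)-5-(hydroxymethyl)-2-iodo-6-methylhept-2-en-4-yl acetate | OC[C@@H](C(C)C)[C@@H](OC(C)=O)/C=C(/C)I
F8 | step 8 | (1S,2Z,4S,6Z,9S,10R)-9-(benzoyloxy)-4-hydroxy-3,7-dimethyl-10-(propan-2-yl)cyclodeca-2,6-dien-1-yl acetate | CC(=O)O[C@H]1/C=C(/C)[C@@H](O)C/C=C(/C)C[C@H](OC(=O)c2ccccc2)[C@H]1C(C)C
F9 | step 8 | (1S,2Z,4R,6Z,9S,10R)-9-(benzoyloxy)-4-[(chloroacetyl)oxy]-3,7-dimethyl-10-(propan-2-yl)cyclodeca-2,6-dien-1-yl acetate | CC(=O)O[C@H]1/C=C(/C)[C@H](OC(=O)CCl)C/C=C(/C)C[C@H](OC(=O)c2ccccc2)[C@H]1C(C)C
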